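Assumption: the stereodescriptors of the given SMILES are taken at face value, (3R,5R,6S) for the 3,6-epoxy end and (3R,5S,6S) for the triol end; ring positions are quoted in carotenoid numbering.

## Retrosynthetic overview

1. C15=C15' is made last by Wittig olefination of two C20 halves: phosphonium salt 50 (3,6-epoxy end) and aldehyde 25 (triol end), followed by desilylation.
2. Triol half: two C5 Horner–Wadsworth–Emmons homologations of ring aldehyde 17; its C5/C6 diol comes from Sharpless epoxidation of allylic alcohol 13 and inverting hydrolysis at C5.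
3. Epoxy half: one C5 homologation of a C15 unit made by adding a C6 dienyl metal to ring ketone 39 (C7 cut off by periodate); alkoxide O6 then displaces the C3 tosylate to close the ether bridge.
4. Both ring units come from one racemic hydroxy ester 6 (mesityl oxide + methyl acetoacetate annulation), resolved by lipase so that each enantiomer feeds one half.
5. Ring order: carbocycle first (step 1), transient oxiranes (steps 9 and 24), 7-oxabicyclo[2.2.1]heptane bridge last (step 29).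

## Ring unit and resolution

Step 1
Reactants: 1 mesityl oxide (4-methylpent-3-en-2-one); 2 methyl acetoacetate
Product: 3 methyl (±)-2,6,6-trimethyl-4-oxocyclohex-2-ene-1-carboxylate
Conditions: ZnCl2 (0.2 equiv), heptane–toluene, reflux, Dean–Stark, 48 h
Reagents that add atoms: none
Why: Lewis-acid-mediated Michael addition followed by intramolecular aldol condensation (Robinson-type annulation) builds the trimethylcyclohexenone with C7 already in place as the ester.

Step 2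
Reactants: 3 keto ester
Product: 4 methyl 4-acetoxy-2,6,6-trimethylcyclohexa-1,3-diene-1-carboxylate
Conditions: isopropenyl acetate, TsOH·H2O (cat.), reflux, acetone distilled off
Reagents that add atoms: isopropenyl acetate, CC(=C)OC(C)=O
Why: thermodynamic acid-catalysed enol acetylation through the γ-position (C6–H, also α to the ester) gives the linear dienol acetate conjugated with the ester.

Step 3
Reactants: 4 dienol acetate
Product: 6 methyl (±)-4-hydroxy-2,6,6-trimethylcyclohex-1-ene-1-carboxylate, via β,γ-unsaturated keto ester 5 (not isolated)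
Conditions: NaBH4, EtOH, 0 °C → rt
Reagents that add atoms: none
Why: ethanolysis frees the dienolate, kinetic α-protonation gives deconjugated ketone 5, and borohydride reduces it faster than it reconjugates (the steroid dienol-acetate to homoallylic-alcohol reduction), leaving C5=C6 in place and C3 racemic.

Step 4
Reactants: 6 racemic hydroxy ester
Product: 7 methyl (4R)-4-acetoxy-2,6,6-trimethylcyclohex-1-ene-1-carboxylate and 8 methyl (4S)-4-hydroxy-2,6,6-trimethylcyclohex-1-ene-1-carboxylate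
Conditions: immobilised Burkholderia cepacia lipase (lipase PS), vinyl acetate, MTBE, 30 °C, to 50% conversion; chromatography
Reagents that add atoms: vinyl acetate, C=COC(C)=O
Why: lipase-catalysed kinetic resolution by irreversible transesterification, the (R)-carbinol being acylated by Kazlauskas' rule (gem-dimethyl flank as large group); both enantiomers are used, 8 for the triol half and 7 for the epoxy half.

## C5 nitrile phosphonate

Step 5
Reactants: 9 3-methylbut-2-enenitrile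
Product: 10 (2E)-4-bromo-3-methylbut-2-enenitrile (E/Z mixture, E drawn)
Conditions: NBS, AIBN (cat.), PhCF3, reflux
Reagents that add atoms: N-bromosuccinimide, O=C1CCC(=O)N1Br
Why: Wohl–Ziegler allylic bromination of a γ-methyl group.

Step 6
Reactants: 10 bromo nitrile
Product: 11 diethyl [(2E)-3-cyano-2-methylprop-2-en-1-yl]phosphonate
Conditions: P(OEt)3, neat, 110 °C
Reagents that add atoms: triethyl phosphite, CCOP(OCC)OCC
Why: Michaelis–Arbuzov reaction of the allylic bromide.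

## Triol half (C20 aldehyde 25)

Step 7
Reactants: 8 (S)-hydroxy ester
Product: 12 methyl (4S)-4-[tert-butyl(dimethyl)silyl]oxy-2,6,6-trimethylcyclohex-1-ene-1-carboxylate
Conditions: TBSCl, imidazole, DMF, rt
Reagents that add atoms: tert-butyldimethylsilyl chloride, CC(C)(C)[Si](C)(C)Cl
Why: standard silylation of the secondary alcohol.

Step 8
Reactants: 12 silyl ether ester
Product: 13 [(4S)-4-[tert-butyl(dimethyl)silyl]oxy-2,6,6-trimethylcyclohex-1-en-1-yl]methanol
Conditions: i-Bu2AlH (2.5 equiv), CH2Cl2, −78 °C; aq. potassium sodium tartrate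
Reagents that add atoms: none
Why: hydride reduction of the conjugated ester to the allylic alcohol needed to direct the epoxidation.

Step 9
Reactants: 13 allylic alcohol
Product: 14 [(1R,4R,6R)-4-[tert-butyl(dimethyl)silyl]oxy-2,2,6-trimethyl-7-oxabicyclo[4.1.0]heptan-1-yl]methanol (oxirane cis to the silyloxy group)
Conditions: Ti(OiPr)4 (0.2 equiv), D-(−)-diethyl tartrate (0.25 equiv), t-BuOOH, 4 Å MS, CH2Cl2, −20 °C
Reagents that add atoms: tert-butyl hydroperoxide, CC(C)(C)OO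
Why: Sharpless asymmetric epoxidation; the tartrate (the enantiomer opposite to the one that gives (2S,3S)-epoxygeraniol) controls the face and sets C5 and C6 regardless of the remote C3 centre.

Step 10
Reactants: 14 epoxy alcohol
Product: 15 (1R,2S,4R)-4-[tert-butyl(dimethyl)silyl]oxy-1-(hydroxymethyl)-2,6,6-trimethylcyclohexane-1,2-diol
Conditions: 0.1 M H2SO4, THF–H2O (2:1), 0 °C, 2 h
Reagents that add atoms: water, O
Why: acid-catalysed epoxide hydrolysis in which water attacks C5 (C6 is neopentylic and deactivated by CH2OH) anti to the oxirane, giving the trans-diaxial diol (Fürst–Plattner) with C5 inverted and C6 retained.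

Step 11
Reactants: 15 triol
Product: 16 (1S,2S,4R)-4-[tert-butyl(dimethyl)silyl]oxy-1,2-dihydroxy-2,6,6-trimethylcyclohexane-1-carbaldehyde
Conditions: Dess–Martin periodinane (1.1 equiv), NaHCO3, CH2Cl2, 0 °C
Reagents that add atoms: none
Why: Dess–Martin oxidation of the only oxidisable (primary) carbinol; the tertiary hydroxyls are inert, and with a slight excess of buffered oxidant at 0 °C the hindered α-hydroxy aldehyde is not cleaved further.

Step 12
Reactants: 16 dihydroxy aldehyde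
Product: 17 (1S,2S,4R)-4-[tert-butyl(dimethyl)silyl]oxy-2,6,6-trimethyl-1,2-bis(trimethylsilyloxy)cyclohexane-1-carbaldehyde
Conditions: TMSOTf (2.5 equiv), Et3N, CH2Cl2, −78 → 0 °C
Reagents that add atoms: trimethylsilyl trifluoromethanesulfonate, C[Si](C)(C)OS(=O)(=O)C(F)(F)F
Why: silylation of both tertiary hydroxyls blocks retro-aldol and α-ketol pathways of the non-enolisable aldehyde under the basic olefination.

Step 13
Reactants: 17 silylated aldehyde; 11 C5 nitrile phosphonate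
Product: 19 (2E,4E)-5-[(1S,2S,4R)-4-[tert-butyl(dimethyl)silyl]oxy-2,6,6-trimethyl-1,2-bis(trimethylsilyloxy)cyclohexyl]-3-methylpenta-2,4-dienenitrile, via sodium phosphonate carbanion 18 (not isolated)
Conditions: 11, NaN(SiMe3)2, THF, −78 °C; then 17, → rt; minor 2Z isomer removed by chromatography
Reagents that add atoms: none
Why: Horner–Wadsworth–Emmons olefination gives the E C7=C8 bond; the ring stereocentres are untouched.

Step 14
Reactants: 19 C15 nitrile
Product: 21 (2E,4E)-5-[(1S,2S,4R)-4-[tert-butyl(dimethyl)silyl]oxy-2,6,6-trimethyl-1,2-bis(trimethylsilyloxy)cyclohexyl]-3-methylpenta-2,4-dienal, via N-aluminio aldimine 20 (not isolated)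
Conditions: i-Bu2AlH (1.3 equiv), CH2Cl2, −78 °C; then aq. potassium sodium tartrate, rt
Reagents that add atoms: water, O
Why: half-reduction of the nitrile to the aluminio aldimine and neutral hydrolysis to the dienal, conditions the silyl ethers tolerate.

Step 15
Reactants: 21 C15 aldehyde; 11 C5 nitrile phosphonate
Product: 23 (2E,4E,6E,8E)-9-[(1S,2S,4R)-4-[tert-butyl(dimethyl)silyl]oxy-2,6,6-trimethyl-1,2-bis(trimethylsilyloxy)cyclohexyl]-3,7-dimethylnona-2,4,6,8-tetraenenitrile, via lithium phosphonate carbanion 22 (not isolated)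
Conditions: 11, LiN(SiMe3)2, THF, −78 °C; then 21, → 0 °C
Reagents that add atoms: none
Why: second Horner–Wadsworth–Emmons homologation, here through the lithium carbanion generated with the lithium amide, which adds to the dienal carbonyl at −78 °C and eliminates on warming to give the E C11=C12 bond.

Step 16
Reactants: 23 C20 nitrile
Product: 25 (2E,4E,6E,8E)-9-[(1S,2S,4R)-4-[tert-butyl(dimethyl)silyl]oxy-2,6,6-trimethyl-1,2-bis(trimethylsilyloxy)cyclohexyl]-3,7-dimethylnona-2,4,6,8-tetraenal, via N-aluminio aldimine 24 (not isolated)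
Conditions: i-Bu2AlH (1.3 equiv), CH2Cl2, −78 °C; then aq. potassium sodium tartrate, rt, dark
Reagents that add atoms: water, O
Why: nitrile half-reduction as in step 14 gives the retinal-type C20 aldehyde.

## C5 ester phosphonate and C6 dienyl iodide

Step 17
Reactants: 26 methyl 3-methylbut-2-enoate
Product: 27 methyl (2E)-4-bromo-3-methylbut-2-enoate (E/Z mixture, E drawn)
Conditions: NBS, AIBN (cat.), PhCF3, reflux
Reagents that add atoms: N-bromosuccinimide, O=C1CCC(=O)N1Br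
Why: Wohl–Ziegler allylic bromination.

Step 18
Reactants: 27 bromo ester
Product: 28 methyl (2E)-4-(diethoxyphosphoryl)-3-methylbut-2-enoate
Conditions: P(OEt)3, neat, 110 °C
Reagents that add atoms: triethyl phosphite, CCOP(OCC)OCC
Why: Michaelis–Arbuzov reaction.

Step 19
Reactants: 29 (2E)-3-methylpent-2-en-4-yn-1-ol
Product: 30 tert-butyl(dimethyl){[(2E)-3-methylpent-2-en-4-yn-1-yl]oxy}silane
Conditions: TBSCl, imidazole, DMF, rt
Reagents that add atoms: tert-butyldimethylsilyl chloride, CC(C)(C)[Si](C)(C)Cl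
Why: silyl protection of the primary alcohol before organometallic chemistry.

Step 20
Reactants: 30 silylated enynol
Product: 32 tert-butyl{[(2E,4E)-5-iodo-3-methylpenta-2,4-dien-1-yl]oxy}dimethylsilane, via alkenylzirconocene chloride 31 (not isolated)
Conditions: Cp2Zr(H)Cl, THF, rt; then I2, 0 °C
Reagents that add atoms: iodine, II
Why: syn-hydrozirconation places zirconium on the terminal alkyne carbon and iodinolysis with retention gives the E vinyl iodide.

## Epoxy half (C20 phosphonium salt 50)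

Step 21
Reactants: 7 (R)-acetate
Product: 33 methyl (4R)-4-hydroxy-2,6,6-trimethylcyclohex-1-ene-1-carboxylate
Conditions: K2CO3 (cat.), MeOH, 0 °C → rt
Reagents that add atoms: none
Why: base-catalysed transesterification removes the acetate without touching the stereocentre.

Step 22
Reactants: 33 (R)-hydroxy ester
Product: 34 methyl (4R)-2,6,6-trimethyl-4-[(4-methylphenyl)sulfonyl]oxycyclohex-1-ene-1-carboxylate
Conditions: TsCl, pyridine, DMAP (cat.), CH2Cl2, 0 °C → rt
Reagents that add atoms: 4-toluenesulfonyl chloride, Cc1ccc(cc1)S(Cl)(=O)=O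
Why: sulfonylation with retention installs the leaving group that is later displaced with inversion by O6.

Step 23
Reactants: 34 tosylate ester
Product: 35 (1R)-4-(hydroxymethyl)-3,5,5-trimethylcyclohex-3-en-1-yl 4-methylbenzenesulfonate
Conditions: i-Bu2AlH (2.5 equiv), CH2Cl2, −78 °C; aq. potassium sodium tartrate
Reagents that add atoms: none
Why: the electrophilic aluminium hydride reduces the ester at −78 °C without displacing the secondary tosylate.

Step 24
Reactants: 35 allylic alcohol tosylate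
Product: 36 (1S,3S,6S)-6-(hydroxymethyl)-1,5,5-trimethyl-7-oxabicyclo[4.1.0]heptan-3-yl 4-methylbenzenesulfonate (oxirane cis to the tosyloxy group)
Conditions: Ti(OiPr)4 (0.2 equiv), L-(+)-diethyl tartrate (0.25 equiv), t-BuOOH, 4 Å MS, CH2Cl2, −20 °C
Reagents that add atoms: tert-butyl hydroperoxide, CC(C)(C)OO
Why: Sharpless asymmetric epoxidation with the enantiomeric tartrate gives the mirror-image oxirane of step 9 under reagent control.

Step 25
Reactants: 36 epoxy alcohol tosylate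
Product: 37 (1S,3R,4S)-3,4-dihydroxy-4-(hydroxymethyl)-3,5,5-trimethylcyclohexyl 4-methylbenzenesulfonate
Conditions: 0.1 M H2SO4, THF–H2O (2:1), 0 °C → rt
Reagents that add atoms: water, O
Why: as in step 10, anti attack of water at C5 (trans-diaxial opening) places the C5 hydroxyl trans to the tosylate; the secondary tosylate survives dilute acid.

Step 26
Reactants: 37 triol tosylate
Product: 38 (1S,3R)-3-hydroxy-3,5,5-trimethyl-4-oxocyclohexyl 4-methylbenzenesulfonate
Conditions: NaIO4 (1.2 equiv), THF–H2O, 0 °C → rt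
Reagents that add atoms: none
Why: periodate glycol cleavage of the flexible primary–tertiary C6–C7 diol excises C7 and unveils the C6 ketone, while the hindered ditertiary trans C5/C6 diol does not form the cyclic periodate ester at a comparable rate.

Step 27
Reactants: 38 hydroxy ketone
Product: 39 (1S,3R)-3,5,5-trimethyl-4-oxo-3-(trimethylsilyloxy)cyclohexyl 4-methylbenzenesulfonate
Conditions: TMSOTf, Et3N, CH2Cl2, −78 → 0 °C
Reagents that add atoms: trimethylsilyl trifluoromethanesulfonate, C[Si](C)(C)OS(=O)(=O)C(F)(F)F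
Why: silylation of the tertiary hydroxyl of a ketone with no α-hydrogen prevents alkoxide quenching and α-ketol shift in the next step.

Step 28
Reactants: 39 silyloxy ketone; 32 dienyl iodide
Product: 42 (1S,3R,4S)-4-[(1E,3E)-5-[tert-butyl(dimethyl)silyl]oxy-3-methylpenta-1,3-dien-1-yl]-4-hydroxy-3,5,5-trimethyl-3-(trimethylsilyloxy)cyclohexyl 4-methylbenzenesulfonate, via dienyllithium 40 (not isolated), via dienylcerium dichloride 41 (not isolated)
Conditions: 32, t-BuLi (2 equiv), Et2O, −78 °C; CeCl3, THF, −78 °C; then 39, −78 → −40 °C; aq. NH4Cl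
Reagents that add atoms: none
Why: 1,2-addition of the weakly basic organocerium occurs axially, antiperiplanar to the axial C5–OSiMe3 bond (polar Felkin–Anh; the equatorial path is blocked by two axial α-substituents), so the new C6 hydroxyl is cis to O5 and trans to the tosylate, with the E,E-diene retained.

Step 29
Reactants: 42 hydroxy tosylate
Product: 44 tert-butyl(dimethyl){[(2E,4E)-3-methyl-5-[(1S,2R,4R)-2,6,6-trimethyl-2-(trimethylsilyloxy)-7-oxabicyclo[2.2.1]heptan-1-yl]penta-2,4-dien-1-yl]oxy}silane, via sodium alkoxide 43 (not isolated)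
Conditions: NaH, 15-crown-5 (cat.), THF, 0 → 50 °C
Reagents that add atoms: none
Why: intramolecular Williamson etherification through a boat conformer, in which the O6 alkoxide displaces the C3 tosylate by SN2 with inversion, so the ether bridge ends up cis to O5 (any O5/O6 silyl shuttling is harmless because five-ring closure from O6 is far faster than four-ring closure from O5).

Step 30
Reactants: 44 bicyclic bis-silyl ether
Product: 45 (1S,2R,4R)-1-[(1E,3E)-5-hydroxy-3-methylpenta-1,3-dien-1-yl]-2,6,6-trimethyl-7-oxabicyclo[2.2.1]heptan-2-ol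
Conditions: TBAF, THF, 0 °C → rt
Reagents that add atoms: none
Why: fluoride cleaves both silyl ethers under non-acidic conditions.

Step 31
Reactants: 45 diol
Product: 46 (2E,4E)-5-[(1S,2R,4R)-2-hydroxy-2,6,6-trimethyl-7-oxabicyclo[2.2.1]heptan-1-yl]-3-methylpenta-2,4-dienal
Conditions: MnO2 (activated, excess), CH2Cl2, rt
Reagents that add atoms: none
Why: chemoselective allylic oxidation; the tertiary alcohol is inert.

Step 32
Reactants: 46 C15 aldehyde; 28 C5 ester phosphonate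
Product: 48 methyl (2E,4E,6E,8E)-9-[(1S,2R,4R)-2-hydroxy-2,6,6-trimethyl-7-oxabicyclo[2.2.1]heptan-1-yl]-3,7-dimethylnona-2,4,6,8-tetraenoate, via sodium phosphonate carbanion 47 (not isolated)
Conditions: 28, NaN(SiMe3)2, THF, −78 °C; then 46, → 0 °C
Reagents that add atoms: none
Why: E-selective Horner–Wadsworth–Emmons olefination; the stabilised carbanion is too weakly basic to disturb the free tertiary alcohol.

Step 33
Reactants: 48 C20 ester
Product: 49 (1S,2R,4R)-1-[(1E,3E,5E,7E)-9-hydroxy-3,7-dimethylnona-1,3,5,7-tetraen-1-yl]-2,6,6-trimethyl-7-oxabicyclo[2.2.1]heptan-2-ol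
Conditions: i-Bu2AlH (3.5 equiv), CH2Cl2, −78 °C; aq. potassium sodium tartrate, dark
Reagents that add atoms: none
Why: 1,2-reduction of the polyenoate to the retinol-type allylic alcohol.

Step 34
Reactants: 49 C20 diol
Product: 50 [(2E,4E,6E,8E)-9-[(1S,2R,4R)-2-hydroxy-2,6,6-trimethyl-7-oxabicyclo[2.2.1]heptan-1-yl]-3,7-dimethylnona-2,4,6,8-tetraen-1-yl]triphenylphosphonium bromide
Conditions: Ph3P·HBr, MeOH–CH2Cl2, 0 °C → rt, dark
Reagents that add atoms: triphenylphosphine hydrobromide, [Br-].c1ccccc1[PH+](c1ccccc1)c1ccccc1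
Why: retinol-type phosphonium salt formation (polyenyl cation trapped by PPh3 at the terminal carbon); the non-allylic tertiary C5–OH and the bicyclic ether, which is acid-stable unlike a 5,6-epoxide, survive.

## Coupling of the halves and deprotection

Step 35
Reactants: 50 C20 phosphonium bromide; 25 C20 aldehyde
Product: 53 (all-E)-(3R,5R,6S,3'R,5'S,6'S)-3'-[tert-butyl(dimethyl)silyl]oxy-5',6'-bis(trimethylsilyloxy)-3,6-epoxy-5,6,5',6'-tetrahydro-β,β-caroten-5-ol, via phosphonium ylide 51 (not isolated), via 15Z isomer 52 (not isolated)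
Conditions: 50, NaN(SiMe3)2 (1.0 equiv), THF, −78 °C; 25, → rt; then EtOAc, reflux, 2 h, dark, Ar
Reagents that add atoms: none
Why: Wittig olefination forms the central C15=C15' bond (the retinal + retinyl-ylide carotene coupling), and the 15Z portion isomerises thermally to the all-E polyene; no stereocentre is involved.

Step 36
Reactants: 53 silylated carotenoid
Product: 54 (3R,5R,6S,3'R,5'S,6'S)-3,6-epoxy-5,6,5',6'-tetrahydro-β,β-carotene-5,3',5',6'-tetrol (target CNP0261804.1)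
Conditions: TBAF (4 equiv), THF, 0 °C → rt, dark; neutral work-up
Reagents that add atoms: none
Why: fluoride removes the TBS and both TMS ethers without acid, which would ionise the tertiary allylic C6'–OH.

## Compound list

1 | mesityl oxide (4-methylpent-3-en-2-one) | CC(=O)C=C(C)C | starting material
2 | methyl acetoacetate | COC(=O)CC(C)=O | starting material
3 | methyl (±)-2,6,6-trimethyl-4-oxocyclohex-2-ene-1-carboxylate | COC(=O)C1C(C)=CC(=O)CC1(C)C | intermediate
4 | methyl 4-acetoxy-2,6,6-trimethylcyclohexa-1,3-diene-1-carboxylate | COC(=O)C1=C(C)C=C(OC(C)=O)CC1(C)C | intermediate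
5 | methyl 2,6,6-trimethyl-4-oxocyclohex-1-ene-1-carboxylate (not isolated) | COC(=O)C1=C(C)CC(=O)CC1(C)C | intermediate
6 | methyl (±)-4-hydroxy-2,6,6-trimethylcyclohex-1-ene-1-carboxylate | COC(=O)C1=C(C)CC(O)CC1(C)C | intermediate
7 | methyl (4R)-4-acetoxy-2,6,6-trimethylcyclohex-1-ene-1-carboxylate | COC(=O)C1=C(C)C[C@@H](OC(C)=O)CC1(C)C | intermediate
8 | methyl (4S)-4-hydroxy-2,6,6-trimethylcyclohex-1-ene-1-carboxylate | COC(=O)C1=C(C)C[C@H](O)CC1(C)C | intermediate
9 | 3-methylbut-2-enenitrile | CC(C)=CC#N | starting material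
10 | (2E)-4-bromo-3-methylbut-2-enenitrile | BrC/C(C)=C/C#N | intermediate
11 | diethyl [(2E)-3-cyano-2-methylprop-2-en-1-yl]phosphonate | CCOP(=O)(OCC)C/C(C)=C/C#N | intermediate
12 | methyl (4S)-4-[tert-butyl(dimethyl)silyl]oxy-2,6,6-trimethylcyclohex-1-ene-1-carboxylate | COC(=O)C1=C(C)C[C@H](O[Si](C)(C)C(C)(C)C)CC1(C)C | intermediate
13 | [(4S)-4-[tert-butyl(dimethyl)silyl]oxy-2,6,6-trimethylcyclohex-1-en-1-yl]methanol | OCC1=C(C)C[C@H](O[Si](C)(C)C(C)(C)C)CC1(C)C | intermediate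
14 | [(1R,4R,6R)-4-[tert-butyl(dimethyl)silyl]oxy-2,2,6-trimethyl-7-oxabicyclo[4.1.0]heptan-1-yl]methanol | OC[C@@]12O[C@]1(C)C[C@H](O[Si](C)(C)C(C)(C)C)CC2(C)C | intermediate
15 | (1R,2S,4R)-4-[tert-butyl(dimethyl)silyl]oxy-1-(hydroxymethyl)-2,6,6-trimethylcyclohexane-1,2-diol | OC[C@]1(O)C(C)(C)C[C@@H](O[Si](C)(C)C(C)(C)C)C[C@]1(C)O | intermediate
16 | (1S,2S,4R)-4-[tert-butyl(dimethyl)silyl]oxy-1,2-dihydroxy-2,6,6-trimethylcyclohexane-1-carbaldehyde | O=C[C@]1(O)C(C)(C)C[C@@H](O[Si](C)(C)C(C)(C)C)C[C@]1(C)O | intermediate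
17 | (1S,2S,4R)-4-[tert-butyl(dimethyl)silyl]oxy-2,6,6-trimethyl-1,2-bis(trimethylsilyloxy)cyclohexane-1-carbaldehyde | O=C[C@]1(O[Si](C)(C)C)C(C)(C)C[C@@H](O[Si](C)(C)C(C)(C)C)C[C@]1(C)O[Si](C)(C)C | intermediate
18 | sodium carbanion of phosphonate 11 (not isolated) | [Na+].CCOP(=O)(OCC)[CH-]/C(C)=C/C#N | intermediate
19 | (2E,4E)-5-[(1S,2S,4R)-4-[tert-butyl(dimethyl)silyl]oxy-2,6,6-trimethyl-1,2-bis(trimethylsilyloxy)cyclohexyl]-3-methylpenta-2,4-dienenitrile | N#C/C=C(C)/C=C/[C@]1(O[Si](C)(C)C)C(C)(C)C[C@@H](O[Si](C)(C)C(C)(C)C)C[C@]1(C)O[Si](C)(C)C | intermediate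
20 | N-(diisobutylaluminio) aldimine from 19 (not isolated) | CC(C)C[Al](CC(C)C)N=C/C=C(C)/C=C/[C@]1(O[Si](C)(C)C)C(C)(C)C[C@@H](O[Si](C)(C)C(C)(C)C)C[C@]1(C)O[Si](C)(C)C | intermediate
21 | (2E,4E)-5-[(1S,2S,4R)-4-[tert-butyl(dimethyl)silyl]oxy-2,6,6-trimethyl-1,2-bis(trimethylsilyloxy)cyclohexyl]-3-methylpenta-2,4-dienal | O=C/C=C(C)/C=C/[C@]1(O[Si](C)(C)C)C(C)(C)C[C@@H](O[Si](C)(C)C(C)(C)C)C[C@]1(C)O[Si](C)(C)C | intermediate
22 | lithium carbanion of phosphonate 11 (not isolated) | [Li+].CCOP(=O)(OCC)[CH-]/C(C)=C/C#N | intermediate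
23 | (2E,4E,6E,8E)-9-[(1S,2S,4R)-4-[tert-butyl(dimethyl)silyl]oxy-2,6,6-trimethyl-1,2-bis(trimethylsilyloxy)cyclohexyl]-3,7-dimethylnona-2,4,6,8-tetraenenitrile | N#C/C=C(C)/C=C/C=C(C)/C=C/[C@]1(O[Si](C)(C)C)C(C)(C)C[C@@H](O[Si](C)(C)C(C)(C)C)C[C@]1(C)O[Si](C)(C)C | intermediate
24 | N-(diisobutylaluminio) aldimine from 23 (not isolated) | CC(C)C[Al](CC(C)C)N=C/C=C(C)/C=C/C=C(C)/C=C/[C@]1(O[Si](C)(C)C)C(C)(C)C[C@@H](O[Si](C)(C)C(C)(C)C)C[C@]1(C)O[Si](C)(C)C | intermediate
25 | (2E,4E,6E,8E)-9-[(1S,2S,4R)-4-[tert-butyl(dimethyl)silyl]oxy-2,6,6-trimethyl-1,2-bis(trimethylsilyloxy)cyclohexyl]-3,7-dimethylnona-2,4,6,8-tetraenal | O=C/C=C(C)/C=C/C=C(C)/C=C/[C@]1(O[Si](C)(C)C)C(C)(C)C[C@@H](O[Si](C)(C)C(C)(C)C)C[C@]1(C)O[Si](C)(C)C | intermediate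
26 | methyl 3-methylbut-2-enoate | COC(=O)C=C(C)C | starting material
27 | methyl (2E)-4-bromo-3-methylbut-2-enoate | BrC/C(C)=C/C(=O)OC | intermediate
28 | methyl (2E)-4-(diethoxyphosphoryl)-3-methylbut-2-enoate | CCOP(=O)(OCC)C/C(C)=C/C(=O)OC | intermediate
29 | (2E)-3-methylpent-2-en-4-yn-1-ol | C#C/C(C)=C/CO | starting material
30 | tert-butyl(dimethyl){[(2E)-3-methylpent-2-en-4-yn-1-yl]oxy}silane | C#C/C(C)=C/CO[Si](C)(C)C(C)(C)C | intermediate
31 | chlorobis(cyclopentadienyl)[(1E,3E)-5-[tert-butyl(dimethyl)silyl]oxy-3-methylpenta-1,3-dien-1-yl]zirconium (not isolated) | Cl[Zr](C1C=CC=C1)(C1C=CC=C1)/C=C/C(C)=C/CO[Si](C)(C)C(C)(C)C | intermediate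
32 | tert-butyl{[(2E,4E)-5-iodo-3-methylpenta-2,4-dien-1-yl]oxy}dimethylsilane | I/C=C/C(C)=C/CO[Si](C)(C)C(C)(C)C | intermediate
33 | methyl (4R)-4-hydroxy-2,6,6-trimethylcyclohex-1-ene-1-carboxylate | COC(=O)C1=C(C)C[C@@H](O)CC1(C)C | intermediate
34 | methyl (4R)-2,6,6-trimethyl-4-[(4-methylphenyl)sulfonyl]oxycyclohex-1-ene-1-carboxylate | COC(=O)C1=C(C)C[C@@H](OS(=O)(=O)c2ccc(C)cc2)CC1(C)C | intermediate
35 | (1R)-4-(hydroxymethyl)-3,5,5-trimethylcyclohex-3-en-1-yl 4-methylbenzenesulfonate | OCC1=C(C)C[C@@H](OS(=O)(=O)c2ccc(C)cc2)CC1(C)C | intermediate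
36 | (1S,3S,6S)-6-(hydroxymethyl)-1,5,5-trimethyl-7-oxabicyclo[4.1.0]heptan-3-yl 4-methylbenzenesulfonate | OC[C@]12O[C@@]1(C)C[C@@H](OS(=O)(=O)c3ccc(C)cc3)CC2(C)C | intermediate
37 | (1S,3R,4S)-3,4-dihydroxy-4-(hydroxymethyl)-3,5,5-trimethylcyclohexyl 4-methylbenzenesulfonate | OC[C@@]1(O)C(C)(C)C[C@H](OS(=O)(=O)c2ccc(C)cc2)C[C@@]1(C)O | intermediate
38 | (1S,3R)-3-hydroxy-3,5,5-trimethyl-4-oxocyclohexyl 4-methylbenzenesulfonate | O=C1C(C)(C)C[C@H](OS(=O)(=O)c2ccc(C)cc2)C[C@@]1(C)O | intermediate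
39 | (1S,3R)-3,5,5-trimethyl-4-oxo-3-(trimethylsilyloxy)cyclohexyl 4-methylbenzenesulfonate | O=C1C(C)(C)C[C@H](OS(=O)(=O)c2ccc(C)cc2)C[C@@]1(C)O[Si](C)(C)C | intermediate
40 | [(1E,3E)-5-[tert-butyl(dimethyl)silyl]oxy-3-methylpenta-1,3-dien-1-yl]lithium (not isolated) | [Li]/C=C/C(C)=C/CO[Si](C)(C)C(C)(C)C | intermediate
41 | dichloro[(1E,3E)-5-[tert-butyl(dimethyl)silyl]oxy-3-methylpenta-1,3-dien-1-yl]cerium (not isolated) | Cl[Ce](Cl)/C=C/C(C)=C/CO[Si](C)(C)C(C)(C)C | intermediate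
42 | (1S,3R,4S)-4-[(1E,3E)-5-[tert-butyl(dimethyl)silyl]oxy-3-methylpenta-1,3-dien-1-yl]-4-hydroxy-3,5,5-trimethyl-3-(trimethylsilyloxy)cyclohexyl 4-methylbenzenesulfonate | CC(C)(C)[Si](C)(C)OC/C=C(C)/C=C/[C@]1(O)C(C)(C)C[C@H](OS(=O)(=O)c2ccc(C)cc2)C[C@@]1(C)O[Si](C)(C)C | intermediate
43 | sodium alkoxide of 42 (not isolated) | [Na+].CC(C)(C)[Si](C)(C)OC/C=C(C)/C=C/[C@]1([O-])C(C)(C)C[C@H](OS(=O)(=O)c2ccc(C)cc2)C[C@@]1(C)O[Si](C)(C)C | intermediate
44 | tert-butyl(dimethyl){[(2E,4E)-3-methyl-5-[(1S,2R,4R)-2,6,6-trimethyl-2-(trimethylsilyloxy)-7-oxabicyclo[2.2.1]heptan-1-yl]penta-2,4-dien-1-yl]oxy}silane | CC(C)(C)[Si](C)(C)OC/C=C(C)/C=C/[C@]12O[C@H](CC1(C)C)C[C@@]2(C)O[Si](C)(C)C | intermediate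
45 | (1S,2R,4R)-1-[(1E,3E)-5-hydroxy-3-methylpenta-1,3-dien-1-yl]-2,6,6-trimethyl-7-oxabicyclo[2.2.1]heptan-2-ol | OC/C=C(C)/C=C/[C@]12O[C@H](CC1(C)C)C[C@@]2(C)O | intermediate
46 | (2E,4E)-5-[(1S,2R,4R)-2-hydroxy-2,6,6-trimethyl-7-oxabicyclo[2.2.1]heptan-1-yl]-3-methylpenta-2,4-dienal | O=C/C=C(C)/C=C/[C@]12O[C@H](CC1(C)C)C[C@@]2(C)O | intermediate
47 | sodium carbanion of phosphonate 28 (not isolated) | [Na+].CCOP(=O)(OCC)[CH-]/C(C)=C/C(=O)OC | intermediate
48 | methyl (2E,4E,6E,8E)-9-[(1S,2R,4R)-2-hydroxy-2,6,6-trimethyl-7-oxabicyclo[2.2.1]heptan-1-yl]-3,7-dimethylnona-2,4,6,8-tetraenoate | COC(=O)/C=C(C)/C=C/C=C(C)/C=C/[C@]12O[C@H](CC1(C)C)C[C@@]2(C)O | intermediate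
49 | (1S,2R,4R)-1-[(1E,3E,5E,7E)-9-hydroxy-3,7-dimethylnona-1,3,5,7-tetraen-1-yl]-2,6,6-trimethyl-7-oxabicyclo[2.2.1]heptan-2-ol | OC/C=C(C)/C=C/C=C(C)/C=C/[C@]12O[C@H](CC1(C)C)C[C@@]2(C)O | intermediate
50 | [(2E,4E,6E,8E)-9-[(1S,2R,4R)-2-hydroxy-2,6,6-trimethyl-7-oxabicyclo[2.2.1]heptan-1-yl]-3,7-dimethylnona-2,4,6,8-tetraen-1-yl]triphenylphosphonium bromide | [Br-].c1ccccc1[P+](c1ccccc1)(c1ccccc1)C/C=C(C)/C=C/C=C(C)/C=C/[C@]12O[C@H](CC1(C)C)C[C@@]2(C)O | intermediate
51 | phosphonium ylide of 50 (not isolated) | c1ccccc1[P+](c1ccccc1)(c1ccccc1)[CH-]/C=C(C)/C=C/C=C(C)/C=C/[C@]12O[C@H](CC1(C)C)C[C@@]2(C)O | intermediate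
52 | (15Z) isomer of 53 (not isolated) | CC(/C=C/C=C(C)/C=C/[C@]12O[C@H](CC1(C)C)C[C@@]2(C)O)=C\C=C/C=C(C)/C=C/C=C(C)/C=C/[C@]1(O[Si](C)(C)C)C(C)(C)C[C@@H](O[Si](C)(C)C(C)(C)C)C[C@]1(C)O[Si](C)(C)C | intermediate
53 | (all-E)-(3R,5R,6S,3'R,5'S,6'S)-3'-[tert-butyl(dimethyl)silyl]oxy-5',6'-bis(trimethylsilyloxy)-3,6-epoxy-5,6,5',6'-tetrahydro-β,β-caroten-5-ol | CC(/C=C/C=C(C)/C=C/[C@]12O[C@H](CC1(C)C)C[C@@]2(C)O)=C\C=C\C=C(C)\C=C\C=C(C)\C=C\[C@]1(O[Si](C)(C)C)C(C)(C)C[C@@H](O[Si](C)(C)C(C)(C)C)C[C@]1(C)O[Si](C)(C)C | intermediate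
54 | (3R,5R,6S,3'R,5'S,6'S)-3,6-epoxy-5,6,5',6'-tetrahydro-β,β-carotene-5,3',5',6'-tetrol | CC(/C=C/C=C(C)/C=C/[C@]12O[C@H](CC1(C)C)C[C@@]2(C)O)=C\C=C\C=C(C)\C=C\C=C(C)\C=C\[C@]1(O)C(C)(C)C[C@@H](O)C[C@]1(C)O | target

## Step count and weak points

Total step count: 36.
Longest linear sequence: 20 steps (steps 1–4, 21–34, 35–36).

Three steps most likely to fail:

Step 4 (lipase resolution; the enantioselectivity on this ring with two CH2 flanks is unproven). Fallback, setting out from 6: the racemate is resolved covalently instead of kinetically. DCC/DMAP esterification of 6 with (S)-O-methylmandelic acid gives two diastereomeric esters that are separated by chromatography: methyl (4R)-4-[(2S)-2-methoxy-2-phenylacetyl]oxy-2,6,6-trimethylcyclohex-1-ene-1-carboxylate F1 and methyl (4S)-4-[(2S)-2-methoxy-2-phenylacetyl]oxy-2,6,6-trimethylcyclohex-1-ene-1-carboxylate F2. K2CO3/MeOH methanolysis of F1 comes back to the route at 33 and that of F2 at 8.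

Step 13 (olefination of the very congested, fully substituted α-silyloxy aldehyde 17). Fallback, setting out from 14: the chain is attached before the oxirane is opened, when the aldehyde carbon is less shielded. Dess–Martin oxidation of 14 gives (1S,4R,6R)-4-[tert-butyl(dimethyl)silyl]oxy-2,2,6-trimethyl-7-oxabicyclo[4.1.0]heptane-1-carbaldehyde F3. Olefination of F3 with carbanion 18 gives (2E,4E)-5-[(1S,4R,6R)-4-[tert-butyl(dimethyl)silyl]oxy-2,2,6-trimethyl-7-oxabicyclo[4.1.0]heptan-1-yl]-3-methylpenta-2,4-dienenitrile F4. Dilute H2SO4 in THF–H2O then opens the oxirane at C5 with inversion (C6 is deactivated by the dienenitrile) to (2E,4E)-5-[(1S,2S,4R)-4-[tert-butyl(dimethyl)silyl]oxy-1,2-dihydroxy-2,6,6-trimethylcyclohexyl]-3-methylpenta-2,4-dienenitrile F5. TMSOTf/Et3N silylation of F5 comes back to the route at 19.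

Step 29 (SN2 closure of the oxanorbornane; E2 loss of the tosylate may compete, and the tosylate must also have survived step 28). Fallback, setting out from 38: the bridge is closed by cation capture with retention instead of displacement with inversion. KO2/18-crown-6 in DMSO inverts C3 to give (2R,4R)-2,4-dihydroxy-2,6,6-trimethylcyclohexan-1-one F6. TMSOTf/Et3N gives (2R,4R)-2,6,6-trimethyl-2,4-bis(trimethylsilyloxy)cyclohexan-1-one F7. Addition of organocerium 41 gives (2R,4R)-1-[(1E,3E)-5-[tert-butyl(dimethyl)silyl]oxy-3-methylpenta-1,3-dien-1-yl]-2,6,6-trimethyl-2,4-bis(trimethylsilyloxy)cyclohexan-1-ol F8, whose C1 configuration does not matter. K2CO3/MeOH removes both trimethylsilyl groups to give (2R,4R)-1-[(1E,3E)-5-[tert-butyl(dimethyl)silyl]oxy-3-methylpenta-1,3-dien-1-yl]-2,6,6-trimethylcyclohexane-1,2,4-triol F9. Catalytic PPTS in CH2Cl2 at −20 °C ionises the tertiary dienylic C6–OH, and the C3–OH, cis to O5, captures the cation on its own face to give (1S,2R,4R)-1-[(1E,3E)-5-[tert-butyl(dimethyl)silyl]oxy-3-methylpenta-1,3-dien-1-yl]-2,6,6-trimethyl-7-oxabicyclo[2.2.1]heptan-2-ol F10. TBAF on F10 comes back to the route at 45.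

Further compounds
F1 | step 4 | methyl (4R)-4-[(2S)-2-methoxy-2-phenylacetyl]oxy-2,6,6-trimethylcyclohex-1-ene-1-carboxylate | COC(=O)C1=C(C)C[C@@H](OC(=O)[C@@H](OC)c2ccccc2)CC1(C)C
F2 | step 4 | methyl (4S)-4-[(2S)-2-methoxy-2-phenylacetyl]oxy-2,6,6-trimethylcyclohex-1-ene-1-carboxylate | COC(=O)C1=C(C)C[C@H](OC(=O)[C@@H](OC)c2ccccc2)CC1(C)C
F3 | step 13 | (1S,4R,6R)-4-[tert-butyl(dimethyl)silyl]oxy-2,2,6-trimethyl-7-oxabicyclo[4.1.0]heptane-1-carbaldehyde | O=C[C@@]12O[C@]1(C)C[C@H](O[Si](C)(C)C(C)(C)C)CC2(C)C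
F4 | step 13 | (2E,4E)-5-[(1S,4R,6R)-4-[tert-butyl(dimethyl)silyl]oxy-2,2,6-trimethyl-7-oxabicyclo[4.1.0]heptan-1-yl]-3-methylpenta-2,4-dienenitrile | N#C/C=C(C)/C=C/[C@@]12O[C@]1(C)C[C@H](O[Si](C)(C)C(C)(C)C)CC2(C)C
F5 | step 13 | (2E,4E)-5-[(1S,2S,4R)-4-[tert-butyl(dimethyl)silyl]oxy-1,2-dihydroxy-2,6,6-trimethylcyclohexyl]-3-methylpenta-2,4-dienenitrile | N#C/C=C(C)/C=C/[C@]1(O)C(C)(C)C[C@@H](O[Si](C)(C)C(C)(C)C)C[C@]1(C)O
F6 | step 29 | (2R,4R)-2,4-dihydroxy-2,6,6-trimethylcyclohexan-1-one | O=C1C(C)(C)C[C@@H](O)C[C@@]1(C)O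
F7 | step 29 | (2R,4R)-2,6,6-trimethyl-2,4-bis(trimethylsilyloxy)cyclohexan-1-one | O=C1C(C)(C)C[C@@H](O[Si](C)(C)C)C[C@@]1(C)O[Si](C)(C)C
F8 | step 29 | (2R,4R)-1-[(1E,3E)-5-[tert-butyl(dimethyl)silyl]oxy-3-methylpenta-1,3-dien-1-yl]-2,6,6-trimethyl-2,4-bis(trimethylsilyloxy)cyclohexan-1-ol (C1 epimers) | CC(C)(C)[Si](C)(C)OC/C=C(C)/C=C/C1(O)C(C)(C)C[C@@H](O[Si](C)(C)C)C[C@@]1(C)O[Si](C)(C)C
F9 | step 29 | (2R,4R)-1-[(1E,3E)-5-[tert-butyl(dimethyl)silyl]oxy-3-methylpenta-1,3-dien-1-yl]-2,6,6-trimethylcyclohexane-1,2,4-triol (C1 epimers) | CC(C)(C)[Si](C)(C)OC/C=C(C)/C=C/C1(O)C(C)(C)C[C@@H](O)C[C@@]1(C)O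
F10 | step 29 | (1S,2R,4R)-1-[(1E,3E)-5-[tert-butyl(dimethyl)silyl]oxy-3-methylpenta-1,3-dien-1-yl]-2,6,6-trimethyl-7-oxabicyclo[2.2.1]heptan-2-ol | CC(C)(C)[Si](C)(C)OC/C=C(C)/C=C/[C@]12O[C@H](CC1(C)C)C[C@@]2(C)O
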